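Ring B (C5–C10) is read as a Diels–Alder cyclohexene whose two new σ-bonds, C8–C9 and C5–C10, flank the C9–C10 dienophile. Because C5–C10 is also the fusion bond of ring A, one intramolecular [4+2] of an acyclic triene closes both rings and sets C5, C9 and C10. The precursor is a 2-silyloxy diene (C5=C6–C7(OSi)=C8–C17) joined through C4(Me)2–C3–C2–C1 to a (Z)-2-alkyl-2-enoate (C9=C10, ester carbon = C20); a dioxolane on C2/C3 steers the facial sense. Afterwards the C7 ketone is turned into the C7=C8 alkene and the C20 ester into the angular methyl.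

Key step: step 9

Remark: C-numbers are the labdane positions of the target (decalin C1–C10; side chain C11–C15 with C16 on C13; C17 on C8; C18/C19 on C4; C20 on C10); (S)-citronellol, D-proline and prenylboronic acid pinacol ester are taken as purchasable.

Step 1
Reactants: 1 (S)-citronellol
Product: 2 tert-butyl{[(3S)-3,7-dimethyloct-6-en-1-yl]oxy}dimethylsilane
Conditions: TBSCl, imidazole, CH2Cl2, 0 → 23 °C
Reagents that add atoms: tert-butyldimethylsilyl chloride, CC(C)(C)[Si](C)(C)Cl
Why: Routine silylation of the primary alcohol (the later C15–O), which must be masked through the hydride and oxidation steps; the C13 stereocentre comes from the chiral pool and is not touched.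

Step 2
Reactants: 2 tert-butyl{[(3S)-3,7-dimethyloct-6-en-1-yl]oxy}dimethylsilane
Product: 4 (4S)-6-[(tert-butyldimethylsilyl)oxy]-4-methylhexanal, via ozonide 3 (not isolated)
Conditions: O3, CH2Cl2, −78 °C; then PPh3, −78 → 23 °C
Reagents that add atoms: ozone, [O-][O+]=O
Why: Ozonolysis of the only (trisubstituted) alkene with reductive work-up should give the aldehyde whose carbonyl carbon becomes C9; the silyl ether is inert.

Step 3
Reactants: 4 (4S)-6-[(tert-butyldimethylsilyl)oxy]-4-methylhexanal; 5 methyl acrylate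
Product: 6 methyl (6S)-8-[(tert-butyldimethylsilyl)oxy]-3-hydroxy-6-methyl-2-methylideneoctanoate (both C3 epimers)
Conditions: 5 (3 equiv), DABCO (1 equiv), MeOH, 23 °C, several days
Reagents that add atoms: none
Why: Morita–Baylis–Hillman reaction joins C9 to C10 and brings in C1 (the methylidene) and C20 (the ester); the carbinol centre is expected to form unselectively and is erased in step 4.

Step 4
Reactants: 6 methyl (6S)-8-[(tert-butyldimethylsilyl)oxy]-3-hydroxy-6-methyl-2-methylideneoctanoate; 7 ethyl vinyl ether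
Product: 9 methyl (2Z,6S)-8-[(tert-butyldimethylsilyl)oxy]-6-methyl-2-(3-oxopropyl)oct-2-enoate, via allyl vinyl ether 8 (not isolated)
Conditions: 7 (solvent), Hg(OAc)2 (0.2 equiv), 35 °C; evaporate; then PhMe, 130 °C (sealed tube)
Reagents that add atoms: none
Why: Transvinylation followed by Claisen rearrangement forms C1–C2 and the C3 aldehyde; in the chair transition state the side chain on the carbinol carbon sits pseudo-equatorial, so it should end trans to the new chain and cis to the ester, which is the (Z)-enoate geometry needed for the C9/C10 relationship.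

Step 5
Reactants: 9 methyl (2Z,6S)-8-[(tert-butyldimethylsilyl)oxy]-6-methyl-2-(3-oxopropyl)oct-2-enoate; 10 prenylboronic acid pinacol ester
Product: 12 methyl (2Z,6S)-8-[(tert-butyldimethylsilyl)oxy]-2-[(2S,3R)-3-hydroxy-4,4-dimethyl-2-(phenylaminooxy)hex-5-en-1-yl]-6-methyloct-2-enoate, via aminoxy aldehyde 11 (not isolated)
Conditions: D-proline (20 mol%), PhNO, CHCl3, 4 °C; then 10 (2 equiv), 4 → 23 °C; aqueous work-up
Reagents that add atoms: nitrosobenzene, O=Nc1ccccc1
Why: Enamine-catalysed O-selective nitroso aldol (α-aminoxylation) should set C2 as (S) under control of D-proline, and the prenylboronate then adds through a closed six-membered transition state at its γ-carbon (creating the quaternary C4 and the vinyl group) anti to the α-C–O bond (Felkin–Anh/Cornforth, reinforced by the (Z)-methyl of the reagent), setting C3 as the anti diol partner.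

Step 6
Reactants: 12 methyl (2Z,6S)-8-[(tert-butyldimethylsilyl)oxy]-2-[(2S,3R)-3-hydroxy-4,4-dimethyl-2-(phenylaminooxy)hex-5-en-1-yl]-6-methyloct-2-enoate
Product: 13 methyl (2Z,6S)-8-[(tert-butyldimethylsilyl)oxy]-2-[(2S,3R)-2,3-dihydroxy-4,4-dimethylhex-5-en-1-yl]-6-methyloct-2-enoate
Conditions: Zn, AcOH, THF, 23 °C
Reagents that add atoms: none
Why: Reductive cleavage of the weak N–O bond should free the C2 hydroxyl without touching the enoate, the vinyl group or the silyl ether.

Step 7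
Reactants: 13 methyl (2Z,6S)-8-[(tert-butyldimethylsilyl)oxy]-2-[(2S,3R)-2,3-dihydroxy-4,4-dimethylhex-5-en-1-yl]-6-methyloct-2-enoate
Product: 14 methyl (2Z,6S)-8-[(tert-butyldimethylsilyl)oxy]-2-{[(4S,5R)-2,2-dimethyl-5-(2-methylbut-3-en-2-yl)-1,3-dioxolan-4-yl]methyl}-6-methyloct-2-enoate
Conditions: 2,2-dimethoxypropane, PPTS (cat.), CH2Cl2, 23 °C
Reagents that add atoms: 2,2-dimethoxypropane, COC(C)(C)OC
Why: Acetalisation of the only 1,2-diol gives the cis-dioxolane that protects C2–O/C3–O and holds C1 and C4 gauche, which pre-organises the tether for step 9.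

Step 8
Reactants: 14 methyl (2Z,6S)-8-[(tert-butyldimethylsilyl)oxy]-2-{[(4S,5R)-2,2-dimethyl-5-(2-methylbut-3-en-2-yl)-1,3-dioxolan-4-yl]methyl}-6-methyloct-2-enoate; 15 pent-1-en-3-one
Product: 16 methyl (2Z,6S)-8-[(tert-butyldimethylsilyl)oxy]-2-({(4S,5R)-2,2-dimethyl-5-[(3E)-2-methyl-5-oxohept-3-en-2-yl]-1,3-dioxolan-4-yl}methyl)-6-methyloct-2-enoate
Conditions: 15 (5 equiv), second-generation Hoveyda–Grubbs catalyst (10 mol%), PhMe, 80 °C
Reagents that add atoms: none
Why: Olefin cross-metathesis of the monosubstituted vinyl group with the enone partner should give the (E)-enone (C5=C6–C7(=O)–C8–C17), the trisubstituted electron-poor enoate being inert to the catalyst.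

Step 9
Reactants: 16 methyl (2Z,6S)-8-[(tert-butyldimethylsilyl)oxy]-2-({(4S,5R)-2,2-dimethyl-5-[(3E)-2-methyl-5-oxohept-3-en-2-yl]-1,3-dioxolan-4-yl}methyl)-6-methyloct-2-enoate
Product: 19 methyl 15-[(tert-butyldimethylsilyl)oxy]-2,3-(isopropylidenedioxy)-7-oxolabdan-20-oate (trans-fused; 8-methyl equatorial), via trimethylsilyl dienol ether 17 (not isolated), via silyl enol ether cycloadduct 18 (not isolated)
Conditions: Me3SiOTf, Et3N, PhMe (0.01 M), 0 → 23 °C; then 170 °C (sealed tube); then K2CO3, MeOH, 23 °C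
Reagents that add atoms: none
Why: Soft enolisation, possible only toward C8, gives the (Z)-2-silyloxy diene C5=C6–C7(OSiMe3)=C8, which should undergo a concerted but asynchronous normal-demand intramolecular [4+2] with the (Z)-enoate C9=C10, the nucleophilic C8 bonding to the enoate β-carbon C9 and C5 to the ester-bearing C10 (C7–O and the C10 ester end up 1,4, the electronically matched orientation); methanolysis then unmasks the C7 ketone and equilibrates C8. The closest known reaction type is the type 1 intramolecular Diels–Alder reaction of a 1,7,9-decatriene carrying a 2-silyloxy diene, also run as the silyl triflate/amine-promoted intramolecular double Michael reaction. Ring B (C5–C6–C7–C8–C9–C10) is closed as the cyclohexene of the cycloaddition, and ring A (C1–C2–C3–C4–C5–C10) is closed by the same C5–C10 bond through the four-atom tether in a chair-like fused arrangement. C9 follows from the (Z)-enoate geometry (C11 cis to the ester, so C11 and C20 end cis), the trans C5/C10 fusion from the endo-ester transition state with the tether exo, the absolute sense from the dioxolane (C2–O equatorial and C3–O axial in the chair-like tether, whereas the other face would force C2–O axial against the C10 ester and a C4 methyl), and C8 from base equilibration to the equatorial methyl. The step needs endo over exo selectivity (trans versus cis fusion) and enough reactivity at a trisubstituted enoate; only the endo preference of the ester and the strain of the exo tether secure the former, so this is the main risk, while regiochemistry is fixed by the tether.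

Step 10
Reactants: 19 methyl 15-[(tert-butyldimethylsilyl)oxy]-2,3-(isopropylidenedioxy)-7-oxolabdan-20-oate
Product: 20 methyl 15-[(tert-butyldimethylsilyl)oxy]-7-hydroxy-2,3-(isopropylidenedioxy)labdan-20-oate (7-OH axial, cis to the 8-methyl)
Conditions: LiBH(s-Bu)3 (L-Selectride), THF, −78 °C; then H2O
Reagents that add atoms: none
Why: The bulky hydride should attack the ketone from the equatorial direction and give the axial alcohol cis to the equatorial C8 methyl (as with 2-methylcyclohexanone), leaving the hindered ester untouched at −78 °C.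

Step 11
Reactants: 20 methyl 15-[(tert-butyldimethylsilyl)oxy]-7-hydroxy-2,3-(isopropylidenedioxy)labdan-20-oate
Product: 21 methyl 15-[(tert-butyldimethylsilyl)oxy]-2,3-(isopropylidenedioxy)labd-7-en-20-oate
Conditions: POCl3, pyridine, 0 → 70 °C
Reagents that add atoms: none
Why: E2 elimination of the axial dichlorophosphate has anti-periplanar axial hydrogens at C8 and C6, and Zaitsev preference should favour loss of the tertiary C8–H to give the trisubstituted C7=C8 alkene (some C6=C7 isomer is possible), which also removes the temporary C7 and C8 stereocentres.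

Step 12
Reactants: 21 methyl 15-[(tert-butyldimethylsilyl)oxy]-2,3-(isopropylidenedioxy)labd-7-en-20-oate
Product: 22 15-[(tert-butyldimethylsilyl)oxy]-2,3-(isopropylidenedioxy)labd-7-en-20-ol
Conditions: LiAlH4, THF, 0 → 66 °C
Reagents that add atoms: none
Why: Hydride reduction of the hindered angular ester to the neopentyl alcohol; alkene, acetonide and silyl ether are stable.

Step 13
Reactants: 22 15-[(tert-butyldimethylsilyl)oxy]-2,3-(isopropylidenedioxy)labd-7-en-20-ol
Product: 23 15-[(tert-butyldimethylsilyl)oxy]-2,3-(isopropylidenedioxy)labd-7-en-20-al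
Conditions: Dess–Martin periodinane, CH2Cl2, 23 °C
Reagents that add atoms: none
Why: Dess–Martin oxidation of the only free hydroxyl under near-neutral conditions gives the non-enolisable angular aldehyde.

Step 14
Reactants: 23 15-[(tert-butyldimethylsilyl)oxy]-2,3-(isopropylidenedioxy)labd-7-en-20-al
Product: 25 15-[(tert-butyldimethylsilyl)oxy]-2,3-(isopropylidenedioxy)labd-7-ene, via hydrazone 24 (not isolated)
Conditions: N2H4·H2O, EtOH, 80 °C; evaporate; then KOtBu, DMSO, 23 °C
Reagents that add atoms: none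
Why: Wolff–Kishner reduction through the preformed hydrazone at room temperature should turn the angular aldehyde into the C20 methyl, the classical outcome for hindered neopentyl aldehydes, while acetonide, silyl ether and the isolated alkene tolerate the base.

Step 15
Reactants: 25 15-[(tert-butyldimethylsilyl)oxy]-2,3-(isopropylidenedioxy)labd-7-ene
Product: 26 labd-7-ene-2,3,15-triol (configuration of the target)
Conditions: 1 M aq. HCl, THF, 23 → 40 °C
Reagents that add atoms: none
Why: Mild aqueous acid should hydrolyse both the acetonide and the primary silyl ether without isomerising the trisubstituted alkene.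

Step 16
Reactants: 26 labd-7-ene-2,3,15-triol
Product: 27 (2S,3R,5S,9R,10S,13S)-labd-7-ene-2,3,15-triol 2,15-diacetate (CNP0144124.1)
Conditions: Ac2O (2.2 equiv), pyridine, 0 → 23 °C
Reagents that add atoms: acetic anhydride, CC(=O)OC(C)=O
Why: The primary C15–OH and the equatorial C2–OH should be acetylated, whereas the axial C3–OH next to the C4 gem-dimethyl group is too hindered to react under these DMAP-free conditions.

Compound list
1 | (S)-citronellol, (3S)-3,7-dimethyloct-6-en-1-ol | OCC[C@@H](C)CCC=C(C)C | starting material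
2 | tert-butyl{[(3S)-3,7-dimethyloct-6-en-1-yl]oxy}dimethylsilane | CC(C)(C)[Si](C)(C)OCC[C@@H](C)CCC=C(C)C | intermediate
3 | 3-{(3S)-5-[(tert-butyldimethylsilyl)oxy]-3-methylpentyl}-5,5-dimethyl-1,2,4-trioxolane (both epimers at the ring CH) | CC(C)(C)[Si](C)(C)OCC[C@@H](C)CCC1OOC(C)(C)O1 | intermediate (not isolated)
4 | (4S)-6-[(tert-butyldimethylsilyl)oxy]-4-methylhexanal | CC(C)(C)[Si](C)(C)OCC[C@@H](C)CCC=O | intermediate
5 | methyl acrylate | C=CC(=O)OC | starting material
6 | methyl (6S)-8-[(tert-butyldimethylsilyl)oxy]-3-hydroxy-6-methyl-2-methylideneoctanoate (both C3 epimers) | CC(C)(C)[Si](C)(C)OCC[C@@H](C)CCC(O)C(=C)C(=O)OC | intermediate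
7 | ethyl vinyl ether | CCOC=C | starting material
8 | methyl (6S)-8-[(tert-butyldimethylsilyl)oxy]-3-(ethenyloxy)-6-methyl-2-methylideneoctanoate (both C3 epimers) | CC(C)(C)[Si](C)(C)OCC[C@@H](C)CCC(OC=C)C(=C)C(=O)OC | intermediate (not isolated)
9 | methyl (2Z,6S)-8-[(tert-butyldimethylsilyl)oxy]-6-methyl-2-(3-oxopropyl)oct-2-enoate | CC(C)(C)[Si](C)(C)OCC[C@@H](C)CC/C=C(/CCC=O)C(=O)OC | intermediate
10 | prenylboronic acid pinacol ester, 4,4,5,5-tetramethyl-2-(3-methylbut-2-en-1-yl)-1,3,2-dioxaborolane | CC(C)=CCB1OC(C)(C)C(C)(C)O1 | starting material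
11 | methyl (2Z,6S)-8-[(tert-butyldimethylsilyl)oxy]-6-methyl-2-[(2S)-3-oxo-2-(phenylaminooxy)propyl]oct-2-enoate | CC(C)(C)[Si](C)(C)OCC[C@@H](C)CC/C=C(/C[C@H](ONc1ccccc1)C=O)C(=O)OC | intermediate (not isolated)
12 | methyl (2Z,6S)-8-[(tert-butyldimethylsilyl)oxy]-2-[(2S,3R)-3-hydroxy-4,4-dimethyl-2-(phenylaminooxy)hex-5-en-1-yl]-6-methyloct-2-enoate | CC(C)(C)[Si](C)(C)OCC[C@@H](C)CC/C=C(/C[C@H](ONc1ccccc1)[C@H](O)C(C)(C)C=C)C(=O)OC | intermediate
13 | methyl (2Z,6S)-8-[(tert-butyldimethylsilyl)oxy]-2-[(2S,3R)-2,3-dihydroxy-4,4-dimethylhex-5-en-1-yl]-6-methyloct-2-enoate | CC(C)(C)[Si](C)(C)OCC[C@@H](C)CC/C=C(/C[C@H](O)[C@H](O)C(C)(C)C=C)C(=O)OC | intermediate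
14 | methyl (2Z,6S)-8-[(tert-butyldimethylsilyl)oxy]-2-{[(4S,5R)-2,2-dimethyl-5-(2-methylbut-3-en-2-yl)-1,3-dioxolan-4-yl]methyl}-6-methyloct-2-enoate | CC(C)(C)[Si](C)(C)OCC[C@@H](C)CC/C=C(/C[C@@H]1OC(C)(C)O[C@@H]1C(C)(C)C=C)C(=O)OC | intermediate
15 | pent-1-en-3-one (ethyl vinyl ketone) | CCC(=O)C=C | starting material
16 | methyl (2Z,6S)-8-[(tert-butyldimethylsilyl)oxy]-2-({(4S,5R)-2,2-dimethyl-5-[(3E)-2-methyl-5-oxohept-3-en-2-yl]-1,3-dioxolan-4-yl}methyl)-6-methyloct-2-enoate | CC(C)(C)[Si](C)(C)OCC[C@@H](C)CC/C=C(/C[C@@H]1OC(C)(C)O[C@@H]1C(C)(C)/C=C/C(=O)CC)C(=O)OC | intermediate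
17 | (3E,5Z)-5-(trimethylsilyloxy)hepta-3,5-dien-2-yl analogue of 16 (silyl dienol ether) | CC(C)(C)[Si](C)(C)OCC[C@@H](C)CC/C=C(/C[C@@H]1OC(C)(C)O[C@@H]1C(C)(C)/C=C/C(O[Si](C)(C)C)=C/C)C(=O)OC | intermediate (not isolated)
18 | methyl 15-[(tert-butyldimethylsilyl)oxy]-2,3-(isopropylidenedioxy)-7-(trimethylsilyloxy)labd-6-en-20-oate (trans-fused; 8-methyl cis to C20) | CC(C)(C)[Si](C)(C)OCC[C@@H](C)CC[C@@H]1[C@H](C)C(O[Si](C)(C)C)=C[C@@H]2C(C)(C)[C@@H](OC(C)(C)O3)[C@@H]3C[C@@]12C(=O)OC | intermediate (not isolated)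
19 | methyl 15-[(tert-butyldimethylsilyl)oxy]-2,3-(isopropylidenedioxy)-7-oxolabdan-20-oate (trans-fused; 8-methyl equatorial, trans to the C9 side chain) | CC(C)(C)[Si](C)(C)OCC[C@@H](C)CC[C@@H]1[C@@H](C)C(=O)C[C@@H]2C(C)(C)[C@@H](OC(C)(C)O3)[C@@H]3C[C@@]12C(=O)OC | intermediate
20 | methyl 15-[(tert-butyldimethylsilyl)oxy]-7-hydroxy-2,3-(isopropylidenedioxy)labdan-20-oate (7-OH axial, cis to the 8-methyl) | CC(C)(C)[Si](C)(C)OCC[C@@H](C)CC[C@@H]1[C@@H](C)[C@@H](O)C[C@@H]2C(C)(C)[C@@H](OC(C)(C)O3)[C@@H]3C[C@@]12C(=O)OC | intermediate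
21 | methyl 15-[(tert-butyldimethylsilyl)oxy]-2,3-(isopropylidenedioxy)labd-7-en-20-oate | CC(C)(C)[Si](C)(C)OCC[C@@H](C)CC[C@@H]1C(C)=CC[C@@H]2C(C)(C)[C@@H](OC(C)(C)O3)[C@@H]3C[C@@]12C(=O)OC | intermediate
22 | 15-[(tert-butyldimethylsilyl)oxy]-2,3-(isopropylidenedioxy)labd-7-en-20-ol | CC(C)(C)[Si](C)(C)OCC[C@@H](C)CC[C@@H]1C(C)=CC[C@@H]2C(C)(C)[C@@H](OC(C)(C)O3)[C@@H]3C[C@@]12CO | intermediate
23 | 15-[(tert-butyldimethylsilyl)oxy]-2,3-(isopropylidenedioxy)labd-7-en-20-al | CC(C)(C)[Si](C)(C)OCC[C@@H](C)CC[C@@H]1C(C)=CC[C@@H]2C(C)(C)[C@@H](OC(C)(C)O3)[C@@H]3C[C@@]12C=O | intermediate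
24 | hydrazone of 23 | CC(C)(C)[Si](C)(C)OCC[C@@H](C)CC[C@@H]1C(C)=CC[C@@H]2C(C)(C)[C@@H](OC(C)(C)O3)[C@@H]3C[C@@]12C=NN | intermediate (not isolated)
25 | 15-[(tert-butyldimethylsilyl)oxy]-2,3-(isopropylidenedioxy)labd-7-ene | CC(C)(C)[Si](C)(C)OCC[C@@H](C)CC[C@@H]1C(C)=CC[C@@H]2C(C)(C)[C@@H](OC(C)(C)O3)[C@@H]3C[C@@]12C | intermediate
26 | labd-7-ene-2,3,15-triol (configuration of the target) | OCC[C@@H](C)CC[C@@H]1C(C)=CC[C@@H]2C(C)(C)[C@@H](O)[C@@H](O)C[C@@]12C | intermediate
27 | (2S,3R,5S,9R,10S,13S)-labd-7-ene-2,3,15-triol 2,15-diacetate (CNP0144124.1) | CC(=O)OCC[C@@H](C)CC[C@@H]1C(C)=CC[C@@H]2C(C)(C)[C@@H](O)[C@@H](OC(C)=O)C[C@@]12C | target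

Total step count: 16. Longest linear sequence: 16 steps (from 1; the route is linear, with 5, 7, 10 and 15 added as purchased building blocks).

Steps most likely to fail

Step 9 (key step). The cycloaddition may stall at the hindered trisubstituted enoate, or the exo transition state may compete and give the cis-fused decalin. The fallback changes the dienophile to the more reactive, more endo-directing aldehyde and uses Lewis-acid activation at low temperature. It sets out from 14. i-Bu2AlH (CH2Cl2, −78 °C) would reduce the ester to the (Z)-allylic alcohol F1, and MnO2 would oxidise it to the (Z)-enal F2. Cross-metathesis with 15 as in step 8 would give the enone–enal F3. t-BuMe2SiOTf/Et3N would give the tert-butyldimethylsilyl dienol ether F4, and Me2AlCl (CH2Cl2, −78 °C) should promote the endo-selective intramolecular Diels–Alder reaction to the cycloadduct F5. Brief aqueous HCl in THF at 0 °C and then DBU would give the keto aldehyde F6. Pinnick oxidation (NaClO2, NaH2PO4, 2-methyl-2-butene) would give the keto acid F7, and esterification with Me3SiCHN2 in MeOH would return to the route at 19.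

Step 8. Metathesis at the vinyl group on the quaternary C4 may be so slow that the catalyst decomposes before conversion. The fallback builds the enone by olefination and sets out from 14. OsO4 (cat.) with N-methylmorpholine N-oxide would dihydroxylate the monosubstituted alkene in preference to the electron-poor trisubstituted enoate, giving the diol F8. NaIO4 would cleave it to the neopentyl aldehyde F9. A Horner–Wadsworth–Emmons reaction with diethyl (2-oxobutyl)phosphonate (Ba(OH)2, THF–H2O) would then give the (E)-enone and return to the route at 16.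

Step 5. The α-aminoxy aldehyde may oligomerise or lose configuration before the allylboration, or the one-pot addition may show poor facial selectivity. The fallback separates the two events through an isolable α-oxy aldehyde and sets out from 9. Amine/copper co-catalysed α-oxyamination with TEMPO (chiral imidazolidinone trifluoroacetate chosen for the (S) product, CuCl2·2H2O, air, acetone, −10 °C) would give the configurationally stable O-(2,2,6,6-tetramethylpiperidin-1-yl) aldehyde F10. Prenylboration with 10 would give the anti alcohol F11. Zn in AcOH would cleave the N–O bond and return to the route at 13.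

Further compounds
F1 | step 9 | (2Z,6S)-8-[(tert-butyldimethylsilyl)oxy]-2-{[(4S,5R)-2,2-dimethyl-5-(2-methylbut-3-en-2-yl)-1,3-dioxolan-4-yl]methyl}-6-methyloct-2-en-1-ol | CC(C)(C)[Si](C)(C)OCC[C@@H](C)CC/C=C(/C[C@@H]1OC(C)(C)O[C@@H]1C(C)(C)C=C)CO
F2 | step 9 | (2Z,6S)-8-[(tert-butyldimethylsilyl)oxy]-2-{[(4S,5R)-2,2-dimethyl-5-(2-methylbut-3-en-2-yl)-1,3-dioxolan-4-yl]methyl}-6-methyloct-2-enal | CC(C)(C)[Si](C)(C)OCC[C@@H](C)CC/C=C(/C[C@@H]1OC(C)(C)O[C@@H]1C(C)(C)C=C)C=O
F3 | step 9 | (2Z,6S)-8-[(tert-butyldimethylsilyl)oxy]-2-({(4S,5R)-2,2-dimethyl-5-[(3E)-2-methyl-5-oxohept-3-en-2-yl]-1,3-dioxolan-4-yl}methyl)-6-methyloct-2-enal | CC(C)(C)[Si](C)(C)OCC[C@@H](C)CC/C=C(/C[C@@H]1OC(C)(C)O[C@@H]1C(C)(C)/C=C/C(=O)CC)C=O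
F4 | step 9 | (3E,5Z)-5-(tert-butyldimethylsilyloxy)hepta-3,5-dien-2-yl dienol ether of F3 | CC(C)(C)[Si](C)(C)OCC[C@@H](C)CC/C=C(/C[C@@H]1OC(C)(C)O[C@@H]1C(C)(C)/C=C/C(O[Si](C)(C)C(C)(C)C)=C/C)C=O
F5 | step 9 | 7,15-bis[(tert-butyldimethylsilyl)oxy]-2,3-(isopropylidenedioxy)labd-6-en-20-al (trans-fused; 8-methyl cis to C20) | CC(C)(C)[Si](C)(C)OCC[C@@H](C)CC[C@@H]1[C@H](C)C(O[Si](C)(C)C(C)(C)C)=C[C@@H]2C(C)(C)[C@@H](OC(C)(C)O3)[C@@H]3C[C@@]12C=O
F6 | step 9 | 15-[(tert-butyldimethylsilyl)oxy]-2,3-(isopropylidenedioxy)-7-oxolabdan-20-al (8-methyl equatorial) | CC(C)(C)[Si](C)(C)OCC[C@@H](C)CC[C@@H]1[C@@H](C)C(=O)C[C@@H]2C(C)(C)[C@@H](OC(C)(C)O3)[C@@H]3C[C@@]12C=O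
F7 | step 9 | 15-[(tert-butyldimethylsilyl)oxy]-2,3-(isopropylidenedioxy)-7-oxolabdan-20-oic acid (8-methyl equatorial) | CC(C)(C)[Si](C)(C)OCC[C@@H](C)CC[C@@H]1[C@@H](C)C(=O)C[C@@H]2C(C)(C)[C@@H](OC(C)(C)O3)[C@@H]3C[C@@]12C(=O)O
F8 | step 8 | methyl (2Z,6S)-8-[(tert-butyldimethylsilyl)oxy]-2-{[(4S,5R)-5-(3,4-dihydroxy-2-methylbutan-2-yl)-2,2-dimethyl-1,3-dioxolan-4-yl]methyl}-6-methyloct-2-enoate (both carbinol epimers) | CC(C)(C)[Si](C)(C)OCC[C@@H](C)CC/C=C(/C[C@@H]1OC(C)(C)O[C@@H]1C(C)(C)C(O)CO)C(=O)OC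
F9 | step 8 | methyl (2Z,6S)-8-[(tert-butyldimethylsilyl)oxy]-2-{[(4S,5R)-2,2-dimethyl-5-(2-methyl-1-oxopropan-2-yl)-1,3-dioxolan-4-yl]methyl}-6-methyloct-2-enoate | CC(C)(C)[Si](C)(C)OCC[C@@H](C)CC/C=C(/C[C@@H]1OC(C)(C)O[C@@H]1C(C)(C)C=O)C(=O)OC
F10 | step 5 | methyl (2Z,6S)-8-[(tert-butyldimethylsilyl)oxy]-6-methyl-2-{(2S)-3-oxo-2-[(2,2,6,6-tetramethylpiperidin-1-yl)oxy]propyl}oct-2-enoate | CC(C)(C)[Si](C)(C)OCC[C@@H](C)CC/C=C(/C[C@H](ON1C(C)(C)CCCC1(C)C)C=O)C(=O)OC
F11 | step 5 | methyl (2Z,6S)-8-[(tert-butyldimethylsilyl)oxy]-2-{(2S,3R)-3-hydroxy-4,4-dimethyl-2-[(2,2,6,6-tetramethylpiperidin-1-yl)oxy]hex-5-en-1-yl}-6-methyloct-2-enoate | CC(C)(C)[Si](C)(C)OCC[C@@H](C)CC/C=C(/C[C@H](ON1C(C)(C)CCCC1(C)C)[C@H](O)C(C)(C)C=C)C(=O)OC
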